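# Proposed total synthesis of CNP0134269.1 by a rhodium-catalysed diene-yne Pauson–Khand reaction

Atom labels used throughout: ring carbons C1 (CHEt), C2 (C=O), C3 (CHMe), C3a, C4(Me)=C5, C6, C7, C7a; side chain C1'H=C2'(Et)–C3'H=C4'H–Ph on C6; CO2H on C7.

## Analysis of the target

Compound 31 is a trans-fused hexahydroinden-2-one. A cyclopentanone (C1, C2, C3, C3a, C7a) shares the C3a–C7a bond with a cyclohexene (C3a, C4, C5, C6, C7, C7a) whose only ring double bond is C4=C5.

It has six stereocentres: the vicinal quaternary carbons C6 (ethyl, dienyl chain) and C7 (ethyl, carboxyl), the fusion carbons C3a and C7a, and the ketone α-carbons C1 and C3. The two ethyl groups on C6 and C7 are cis, as are the carboxyl and the dienyl chain. C3a–H lies on the face of the two ethyl groups and C7a–H on the face of the carboxyl. The ethyl on C1 and the methyl on C3 are each trans to the ring carbon on the neighbouring fusion atom.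

C1 and C3 are epimerisable and appear to sit in their most stable arrangement, so only C6, C7, C3a and C7a call for kinetic control.

The sensitive groups are:
- the (1E,3E)-4-phenylbutadienyl unit, which is reduced by dissolving metals, is acid-labile and binds low-valent metals;
- the carboxyl group wedged between two quaternary carbons, whose esters resist hydrolysis and which would capture a free C1' hydroxyl as a γ-lactone;
- the enolisable ketone.

The main difficulty is that C6 and C7 each carry an ethyl group next to a second substituent of similar size. No reagent can distinguish their faces, and C3a must then be placed relative to them across the ring.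

The strategy rests on the cyclopentanone. Its carbonyl carbon C2 sits between C1 and C3, and the C3a–C7a bond is shared with the cyclohexene right next to C4=C5. Read at the C1=C7a enone level, this is what a carbonylative [2+2+1] cycloaddition leaves behind when an alkyne (C1≡C7a), the far double bond (C3a=C3) of a (Z)-1,3-diene and CO are joined, with C5=C4 and C6–C7 as the tether.

## Retrosynthetic reasoning

**31 ⇒ 30.** The last bond cut is the O–CH3 bond of the methyl ester 30. The ester is kept to the end because the acyl carbon is shielded by two quaternary carbons; it is removed by attack at the methyl carbon, which the shielding does not affect, so no hydrolysis is needed in the presence of the diene.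

**30 ⇒ 28 + 29; 28 ⇒ 24 + 27.** The dienyl chain is cut at C3'=C4' (phosphonate 29 on enal 28) and at C1'=C2' (formyl ylide 27 on aldehyde 24). Both olefinations are (E)-selective by their nature and leave the ketone alone. The chain has to come after the ring-forming and reducing steps, because a phenylbutadiene would not survive a dissolving-metal reduction and would offer the rhodium catalyst a second diene.

**24 ⇒ 23.** The C1' aldehyde is traced back to a diethyl acetal. A protected C1' alcohol was rejected: once freed it would sit cis and vicinal to the C7 ester on two fully substituted carbons and would close to a γ-lactone before it could be oxidised. Carrying C1' at the aldehyde level from the first step removes that hazard and an oxidation step.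

**23 ⇒ 21.** The C7a–H and C1–H bonds are removed to give the C1=C7a enone 21. Forward, a dissolving-metal reduction has to deliver hydrogen to C7a anti to C3a–H, and C1 then settles under base. The ester is not saponified before this step: C3a–H in 21 is γ to the enone and allylic to C4=C5, so hydroxide would risk scrambling C3a.

**21 ⇒ 19 + 20.** This is the key disconnection. C3a–C7a, C1–C2 and C2–C3 are cut together, which opens both rings and leaves the open-chain diene-yne 19 and carbon monoxide 20. Nowhere else can three bonds and two rings be removed in one operation while the two quaternary carbons stay in an acyclic chain that a sigmatropic rearrangement can build. The forward reaction must choose one face of the C3a=C3 alkene relative to C6/C7.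

**19 ⇒ 18 ⇒ 17.** The alkyne is formed last before the key step, from the butanoyl ketone 17 through enol triflate 18. Only the propyl side of that ketone can enolise. Unveiling the alkyne after the diene is deliberate: an alkenylpalladium species at C4, cis to C6, would add 5-exo to an alkyne on C7.

**17 ⇒ 15 + 16; 15 ⇒ 13 + 14; 13 ⇒ 12.** The (Z,E)-diene is cut at the C4–C3a single bond (boronic acid 16 on iodoalkene 15) and then at C5=C4 (iodo-ylide from 14 on aldehyde 13). The trisubstituted (Z)-geometry is thus fixed by a kinetically controlled olefination and carried through a stereoretentive coupling, not left to an allylic ylide. The aldehyde 13 comes from the propenyl group of 12 by cleavage of its double bond.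

**12 ⇒ 10.** The C6–C7 bond is cut by a [3,3] shift of the allyl β-keto ester 10. This is where both quaternary carbons are made. A concerted rearrangement through a chair can join two fully substituted carbons, and the single carbinol stereocentre of 10 dictates both new centres before being lost later as a two-carbon fragment. The β-keto ester is chosen because its lithium chelate fixes the geometry at C7, and because the ketone is the latent alkyne.

**10 ⇒ 7 + 9, and the side components.** Ester 10 is cut at the acyl–oxygen bond into alcohol 7 and keto ester 9 (from 8 by alkylation). The (E)-trisubstituted alkene of 7 comes from iodide 6 and, through the non-isolated alanate 5, from propargylic alcohol 4 by directed trans-hydrometalation. The stereocentre of 4 is set by asymmetric reduction of ynone 3, made from 1 and 2. Ylide 27 is made from 25 and 26.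

## Alternatives that were turned down

Alternative 1: The cut is the C3–C3a bond of the five-membered ring. Forward, a rhodium carbenoid at C3 (from a diazo group flanked by the C2 ketone and an ester, on a side chain of C7a) would insert into the pseudo-equatorial allylic C3a–H bond of a preformed cyclohexene. The product would be the trans-fused β-keto ester A1.
- For: 1,5-insertion of such carbenoids into activated C–H bonds is dependable. The equatorial C–H bond leads straight to the trans fusion without a dissolving-metal step. The but-1-ynyl group on C6 of A1 is a compact precursor of the dienyl chain.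
- Against: the key step makes one ring and one bond. The cyclohexene with C6, C7 and C7a in place must already exist, so the real difficulty is untouched. The carbenoid has competitors for C3a–H: the adjacent C4=C5 bond (cyclopropanation) and the methyl C–H bonds of the C1 ethyl group (also a five-membered closure). A1 still needs its C3 ester exchanged for methyl and its alkyne converted into the diene beside the ketone.
- Comparison: on the ring fusion this alternative is the stronger one, since the chosen route relies on a face-selective cycloaddition and a reduction for C3a and C7a. The chosen route offers both rings and three C–C bonds in one step from an open chain assembled by a single rearrangement.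

Alternative 2: The cut is the C5–C6 bond. Forward, zerovalent palladium would insert into the C5–I bond of a (Z)-iodoalkene on C3a of a finished cyclopentanone. The alkenylpalladium would add 6-exo to C6 of a 1,3-diene tethered through C7, and the allylpalladium would lose a benzylic hydrogen. The product A2 is the methyl ester of the target, the same compound as 30.
- For: the cyclohexene, the quaternary carbon C6 and the styryl diene appear together, no protecting group is needed at C1', and the target is one step away.
- Against: the insertion must create a quaternary carbon next to the quaternary C7 at a fully substituted diene terminus. Its face is controlled only by the ethyl/ester pair on C7, which a metal can hardly tell apart. The allylpalladium can eliminate in more than one direction, and the geometry of the new C1'=C2' bond is not fixed by the mechanism. The substrate already carries C1, C3, C3a, C7a and an acyclic quaternary C7, built linearly.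
- Comparison: it is stronger in step count after the key step and needs no redox work at C1'. The chosen route sets C6 and C7 together, early, through a cyclic transition state and leaves only C3a to the metal.

Alternative 3: The cut is again C6–C7, inside a ring-contracting [3,3] shift. The silyl ketene acetal of a δ-lactone (ring oxygen on C4, which also bears the C5=C6 alkenyl group; carbonyl attached to C7) would rearrange through a boat. C6–C7 and C4=C5 form while C4–O breaks, giving the cyclohexene acid A3.
- For: the ring fixes the ketene acetal geometry and enforces the boat, so the C6/C7 relationship and its relation to C3a/C7a follow from the lactone. The acid is liberated without hydrolysis.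
- Against: the lactone must already contain C3a, C7a, a tertiary carbinol centre at C4 and a geometrically defined trisubstituted alkene. A3 still lacks the five-membered ring: C1 and C3 are 1,1-disubstituted alkene carbons and C2 is missing, so the cyclopentanone, C1 and C3 all remain to be made. Its silyl-protected C1' oxygen would close onto the C7 acid once deprotected.
- Comparison: on the C6/C7 pair it is at least as strong as the chosen route, which relies on a lithium chelate and not a ring for the ketene acetal geometry. The chosen route uses the same kind of rearrangement on an open chain and then gains both rings at once.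

Key step: step 13

## Route

Remark on the chemistry: the arrangement at C1 and C3 of 31 (each substituent trans to the ring carbon on the neighbouring fusion atom) is taken to be the thermodynamically preferred one of the trans-fused ketone, so both centres are left to base equilibration.

Remark on names: locants and descriptors of 21–31 follow the ring numbering of the analysis (carboxyl carbon on C7). TsDPEN is N-(p-toluenesulfonyl)-1,2-diphenylethylenediamine; dppf is 1,1'-bis(diphenylphosphino)ferrocene.

Step 1
Reactants: 1 3,3-diethoxyprop-1-yne; 2 N-methoxy-N-methylacetamide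
Product: 3 5,5-diethoxypent-3-yn-2-one
Conditions: n-BuLi, THF, −78 °C; then 2, −78 → 0 °C; aq. NH4Cl
Reagents that add atoms: none
Why: Acylation of a lithium acetylide with a Weinreb amide; the chelated tetrahedral intermediate survives until work-up, so the reaction should stop at the ynone.

Step 2
Reactants: 3 5,5-diethoxypent-3-yn-2-one
Product: 4 (2R)-5,5-diethoxypent-3-yn-2-ol
Conditions: RuCl[(R,R)-TsDPEN](p-cymene) (1 mol %), i-PrOH, rt
Reagents that add atoms: none
Why: Noyori asymmetric transfer hydrogenation of an alkynyl methyl ketone; by analogy with other but-3-yn-2-ones the (R,R)-ligand should deliver hydride to the face that gives the (R)-carbinol (the antipodal catalyst is equally available). This is the only stereocentre introduced by a reagent; it later controls C6 and C7.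

Step 3
Reactants: 4 (2R)-5,5-diethoxypent-3-yn-2-ol
Product: 6 (2R,3Z)-5,5-diethoxy-4-iodopent-3-en-2-ol, via cyclic vinylalanate 5 (not isolated)
Conditions: NaAlH2(OCH2CH2OCH3)2, THF, 0 °C; then I2, THF, −78 °C
Reagents that add atoms: iodine, [I][I]
Why: Hydroxyl-directed trans-hydroalumination of a propargylic alcohol puts hydride on the proximal and aluminium on the distal alkyne carbon inside a five-membered alanate. Iodinolysis with retention should give the (Z)-γ-iodo allylic alcohol.

Step 4
Reactants: 6 (2R,3Z)-5,5-diethoxy-4-iodopent-3-en-2-ol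
Product: 7 (2R,3E)-4-(diethoxymethyl)hex-3-en-2-ol
Conditions: Et2Zn (2.5 equiv), Pd(dppf)Cl2 (5 mol %), THF, 50 °C
Reagents that add atoms: diethylzinc, CC[Zn]CC
Why: Negishi coupling of an alkenyl iodide proceeds with retention, so ethyl ends up cis to the carbinol carbon and the acetal trans to it. The bidentate phosphine suppresses β-hydride elimination, and the zinc alkoxide formed from the free hydroxyl is harmless.

Step 5
Reactants: 8 ethyl 3-oxohexanoate
Product: 9 ethyl 2-ethyl-3-oxohexanoate (racemic)
Conditions: EtI, K2CO3, acetone, reflux
Reagents that add atoms: iodoethane, CCI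
Why: C-alkylation of a β-keto ester enolate with a primary iodide; mono-alkylation is favoured because the product is less acidic and more hindered.

Step 6
Reactants: 7 (2R,3E)-4-(diethoxymethyl)hex-3-en-2-ol; 9 ethyl 2-ethyl-3-oxohexanoate
Product: 10 (2R,3E)-4-(diethoxymethyl)hex-3-en-2-yl 2-ethyl-3-oxohexanoate (both epimers at the α-carbon of the keto ester)
Conditions: 9 (3 equiv), DMAP (0.3 equiv), toluene, 110 °C, 4 Å molecular sieves
Reagents that add atoms: none
Why: Amine-catalysed transesterification of a β-keto ester, which runs through an acylketene and needs only the one α-hydrogen that 9 has. The ethanol released matches the acetal, so no acetal exchange can arise.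

Step 7
Reactants: 10 (2R,3E)-4-(diethoxymethyl)hex-3-en-2-yl 2-ethyl-3-oxohexanoate
Product: 12 methyl (2S,3S,4E)-2-butanoyl-3-(diethoxymethyl)-2,3-diethylhex-4-enoate, via rearranged keto acid 11 (not isolated)
Conditions: LiN(i-Pr)2 (2.3 equiv), THF, −78 → 60 °C; cold dilute HCl to pH 4, extraction; then CH3I, K2CO3, DMF, 0 °C
Reagents that add atoms: iodomethane, CI
Why: Dianionic Carroll (ester dienolate Claisen) rearrangement: the U-shaped, lithium-bridged dienolate holds the C7 ethyl cis to the allylic oxygen, the (E)-alkene holds the C6 ethyl cis to the carbinol carbon, and a chair with the carbinol methyl equatorial forms C6–C7 with both ethyl groups axial, which should translate the (R)-carbinol into (2S,3S)-12 with an (E)-propenyl group. Cold work-up and immediate methylation of the carboxylate keep the β-keto acid 11 from losing CO2.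

Step 8
Reactants: 12 methyl (2S,3S,4E)-2-butanoyl-3-(diethoxymethyl)-2,3-diethylhex-4-enoate
Product: 13 methyl (2S,3R)-2-butanoyl-3-(diethoxymethyl)-2,3-diethyl-4-oxobutanoate
Conditions: O3, CH2Cl2, pyridine, −78 °C (Sudan Red 7B end point); then Me2S
Reagents that add atoms: ozone, [O-][O+]=O
Why: Ozonolysis of the only C=C bond; with pyridine present the aldehyde forms directly. The former carbinol carbon and its methyl leave, so the controlling stereocentre is removed without trace.

Step 9
Reactants: 13 methyl (2S,3R)-2-butanoyl-3-(diethoxymethyl)-2,3-diethyl-4-oxobutanoate; 14 ethyltriphenylphosphonium iodide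
Product: 15 methyl (2S,3S,4Z)-2-butanoyl-3-(diethoxymethyl)-2,3-diethyl-5-iodohex-4-enoate
Conditions: 14, n-BuLi, THF, 0 °C; I2, −78 °C; NaN(SiMe3)2, −20 °C; then 13, −78 → −20 °C
Reagents that add atoms: iodine, [I][I]
Why: Stork–Zhao-type olefination with the α-iodo ylide gives (Z)-2-iodoalkenes under kinetic control, so C6 ends up cis to iodine. The aldehyde is far more reactive than the hindered ketone, and the ylide is too weak a base to enolise the butanoyl group and trigger an aldol closure onto C5.

Step 10
Reactants: 15 methyl (2S,3S,4Z)-2-butanoyl-3-(diethoxymethyl)-2,3-diethyl-5-iodohex-4-enoate; 16 (E)-prop-1-en-1-ylboronic acid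
Product: 17 methyl (2S,3S,4Z,6E)-2-butanoyl-3-(diethoxymethyl)-2,3-diethyl-5-methylocta-4,6-dienoate
Conditions: Pd(dppf)Cl2 (5 mol %), Cs2CO3, THF/H2O, 45 °C
Reagents that add atoms: none
Why: Suzuki–Miyaura coupling retains the geometry of both partners and so should give the (4Z,6E)-diene. It is run while C7 still carries the ketone, because an alkyne there would trap the alkenylpalladium by 5-exo carbopalladation.

Step 11
Reactants: 17 methyl (2S,3S,4Z,6E)-2-butanoyl-3-(diethoxymethyl)-2,3-diethyl-5-methylocta-4,6-dienoate
Product: 18 methyl (2S,3S,4Z,6E)-3-(diethoxymethyl)-2,3-diethyl-5-methyl-2-[(1Z)-1-(trifluoromethanesulfonyloxy)but-1-en-1-yl]octa-4,6-dienoate (mainly the (1Z)-enol triflate)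
Conditions: KN(SiMe3)2, THF, −78 °C; PhN(SO2CF3)2, −78 → 0 °C
Reagents that add atoms: N-phenylbis(trifluoromethanesulfonimide), FC(F)(F)S(=O)(=O)N(c1ccccc1)S(=O)(=O)C(F)(F)F
Why: The ketone can enolise only toward the propyl group because C7 is quaternary; O-sulfonylation of the potassium enolate gives the enol triflate, the ester having no α-hydrogen.

Step 12
Reactants: 18 the enol triflate of step 11
Product: 19 methyl (2R,3S,4Z,6E)-2-(but-1-yn-1-yl)-3-(diethoxymethyl)-2,3-diethyl-5-methylocta-4,6-dienoate
Conditions: LiN(i-Pr)2 (2.5 equiv), THF, −78 → −30 °C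
Reagents that add atoms: none
Why: Base-induced β-elimination of triflate from an enol triflate gives the internal alkyne; the low temperature is meant to prevent propargyl–allenyl isomerisation and deprotonation of the diene methyl group.

Step 13
Reactants: 19 methyl (2R,3S,4Z,6E)-2-(but-1-yn-1-yl)-3-(diethoxymethyl)-2,3-diethyl-5-methylocta-4,6-dienoate; 20 carbon monoxide
Product: 21 methyl (3S,3aR,6S,7R)-6-(diethoxymethyl)-1,6,7-triethyl-3,4-dimethyl-2-oxo-3,3a,6,7-tetrahydro-2H-indene-7-carboxylate
Conditions: [RhCl(CO)2]2 (5 mol %), CO (1 atm), ClCH2CH2Cl, 80 °C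
Reagents that add atoms: none
Why: Monovalent rhodium binds the alkyne and the diene; oxidative cyclisation joins C7a to C3a, which closes the cyclohexene in a 6-exo sense (the tether C7–C6–C5=C4 delivers the inner diene carbon C3a to the alkyne) and gives a rhodacyclopentene with trivalent rhodium on C1 and C3. CO then inserts into a Rh–C bond and reductive elimination forms C1–C2 and C2–C3, closing the cyclopentenone as its C1=C7a enone. The closest known reaction type is the rhodium-catalysed intramolecular Pauson–Khand ([2+2+1]) reaction of diene-ynes and of 1,7-enynes under CO; here the first double bond of the diene lies inside the tether and, being cis, holds the reacting alkene against the alkyne, while the two quaternary carbons add a Thorpe–Ingold bias. C3 is set by suprafacial addition to the (E)-alkene, so its methyl ends up trans to C4 on C3a. C3a is set by the alkene face that is presented: in the half-chair of the forming ring the C7 substituent lying in the plane of the new C1=C7a bond runs into the ethyl group on C1 (allylic 1,3-strain), so the flat ester should take that place and the C7 ethyl the axial one, which puts C3a–H on the face of the two ethyl groups. The step therefore needs diastereofacial selectivity, secured by the ethyl/ester pair on C7, and chemoselectivity for [2+2+1] over [4+2], secured by the two-atom link between the alkyne and the diene terminus, which is too short for a Diels–Alder-type closure.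

Step 14
Reactants: 21 the enone of step 13
Product: 23 methyl (1S,3S,3aR,6S,7R,7aR)-6-(diethoxymethyl)-1,6,7-triethyl-3,4-dimethyl-2-oxo-2,3,3a,6,7,7a-hexahydro-1H-indene-7-carboxylate, via C1-epimeric ketone mixture 22 (not isolated)
Conditions: Li (2.5 equiv), NH3(l)/THF, t-BuOH (1 equiv), −78 °C; solid NH4Cl; then NaOMe (cat.), MeOH, rt
Reagents that add atoms: none
Why: Dissolving-metal conjugate reduction: the β-carbanion at C7a should be protonated axially, anti to C3a–H and on the face away from the axial C7 ethyl, giving the trans fusion, which is also the more stable one since both five-ring bonds are then equatorial. Limited lithium and short contact at −78 °C are meant to spare the hindered ester and the isolated C4=C5 bond; methoxide then equilibrates C1 (and C3) to the all-trans arrangement.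

Step 15
Reactants: 23 the acetal ketone of step 14
Product: 24 methyl (1S,3S,3aR,6S,7R,7aR)-1,6,7-triethyl-6-formyl-3,4-dimethyl-2-oxo-2,3,3a,6,7,7a-hexahydro-1H-indene-7-carboxylate
Conditions: 2 M HCl, THF, 40 °C
Reagents that add atoms: water, O
Why: Acid hydrolysis of the diethyl acetal releases the C1' aldehyde without ever passing through a free alcohol, so no lactone can form; the ketone α-centres are already in their stable arrangement.

Step 16
Reactants: 25 propyltriphenylphosphonium bromide; 26 ethyl formate
Product: 27 2-(triphenylphosphoranylidene)butanal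
Conditions: KOt-Bu, THF, 0 °C; then 26, 0 °C → rt
Reagents that add atoms: none
Why: C-formylation of a non-stabilised ylide with a formate ester; the ethoxide released deprotonates the acylphosphonium salt to the stabilised ylide.

Step 17
Reactants: 24 the aldehyde of step 15; 27 2-(triphenylphosphoranylidene)butanal
Product: 28 methyl (1S,3S,3aR,6R,7R,7aR)-1,6,7-triethyl-6-[(1E)-2-formylbut-1-en-1-yl]-3,4-dimethyl-2-oxo-2,3,3a,6,7,7a-hexahydro-1H-indene-7-carboxylate
Conditions: toluene, 110 °C
Reagents that add atoms: none
Why: Wittig reaction of a stabilised formyl ylide, which is (E)-selective (C6 trans to the formyl group) and reacts with aldehydes only, so the ketone is untouched; heat is needed for the neopentyl aldehyde.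

Step 18
Reactants: 28 the enal of step 17; 29 diethyl benzylphosphonate
Product: 30 methyl (1S,3S,3aR,6R,7R,7aR)-1,6,7-triethyl-6-[(1E,3E)-2-ethyl-4-phenylbuta-1,3-dien-1-yl]-3,4-dimethyl-2-oxo-2,3,3a,6,7,7a-hexahydro-1H-indene-7-carboxylate
Conditions: 29, NaH, THF, 0 °C; then 28, 0 °C → rt
Reagents that add atoms: none
Why: Horner–Wadsworth–Emmons olefination with a benzylphosphonate anion gives the (E)-styryl bond and leaves the C1'=C2' geometry alone; the aldehyde reacts far faster than the flanked ketone, whose possible enolisation is harmless because C1 and C3 are at equilibrium.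

Step 19
Reactants: 30 the methyl ester of step 18
Product: 31 (1S,3S,3aR,6R,7R,7aR)-1,6,7-triethyl-6-[(1E,3E)-2-ethyl-4-phenylbuta-1,3-dien-1-yl]-3,4-dimethyl-2-oxo-2,3,3a,6,7,7a-hexahydro-1H-indene-7-carboxylic acid
Conditions: NaSEt, DMF, 80 °C; then aq. HCl
Reagents that add atoms: none
Why: Ester cleavage by SN2 attack of thiolate at the methyl carbon, which is unaffected by the steric shielding of the acyl carbon and needs no hydroxide; the diene and the equilibrated ketone should tolerate it.

## Compound list

1 | 3,3-diethoxyprop-1-yne | C#CC(OCC)OCC | starting material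
2 | N-methoxy-N-methylacetamide | CC(=O)N(C)OC | starting material
3 | 5,5-diethoxypent-3-yn-2-one | CC(=O)C#CC(OCC)OCC | intermediate
4 | (2R)-5,5-diethoxypent-3-yn-2-ol | C[C@@H](O)C#CC(OCC)OCC | intermediate
5 | sodium salt of the cyclic vinylalanate from 4 (five-membered O–Al–C=C ring, aluminium on the acetal-bearing carbon, two 2-methoxyethoxy groups on aluminium) | C[C@H]1O[Al-](OCCOC)(OCCOC)C(C(OCC)OCC)=C1.[Na+] | intermediate
6 | (2R,3Z)-5,5-diethoxy-4-iodopent-3-en-2-ol | C[C@@H](O)/C=C(\I)C(OCC)OCC | intermediate
7 | (2R,3E)-4-(diethoxymethyl)hex-3-en-2-ol | C[C@@H](O)/C=C(\CC)C(OCC)OCC | intermediate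
8 | ethyl 3-oxohexanoate | CCCC(=O)CC(=O)OCC | starting material
9 | ethyl 2-ethyl-3-oxohexanoate (racemic) | CCCC(=O)C(CC)C(=O)OCC | intermediate
10 | (2R,3E)-4-(diethoxymethyl)hex-3-en-2-yl 2-ethyl-3-oxohexanoate (both epimers at the keto ester α-carbon) | CCCC(=O)C(CC)C(=O)O[C@H](C)/C=C(\CC)C(OCC)OCC | intermediate
11 | (2S,3S,4E)-2-butanoyl-3-(diethoxymethyl)-2,3-diethylhex-4-enoic acid | CCCC(=O)[C@@](CC)(C(=O)O)[C@@](CC)(C(OCC)OCC)/C=C/C | intermediate
12 | methyl (2S,3S,4E)-2-butanoyl-3-(diethoxymethyl)-2,3-diethylhex-4-enoate | CCCC(=O)[C@@](CC)(C(=O)OC)[C@@](CC)(C(OCC)OCC)/C=C/C | intermediate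
13 | methyl (2S,3R)-2-butanoyl-3-(diethoxymethyl)-2,3-diethyl-4-oxobutanoate | CCCC(=O)[C@@](CC)(C(=O)OC)[C@@](CC)(C(OCC)OCC)C=O | intermediate
14 | ethyltriphenylphosphonium iodide | CC[P+](c1ccccc1)(c1ccccc1)c1ccccc1.[I-] | starting material
15 | methyl (2S,3S,4Z)-2-butanoyl-3-(diethoxymethyl)-2,3-diethyl-5-iodohex-4-enoate | CCCC(=O)[C@@](CC)(C(=O)OC)[C@@](CC)(C(OCC)OCC)/C=C(\I)C | intermediate
16 | (E)-prop-1-en-1-ylboronic acid | C/C=C/B(O)O | starting material
17 | methyl (2S,3S,4Z,6E)-2-butanoyl-3-(diethoxymethyl)-2,3-diethyl-5-methylocta-4,6-dienoate | CCCC(=O)[C@@](CC)(C(=O)OC)[C@@](CC)(C(OCC)OCC)/C=C(C)\C=C\C | intermediate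
18 | methyl (2S,3S,4Z,6E)-3-(diethoxymethyl)-2,3-diethyl-5-methyl-2-[(1Z)-1-(trifluoromethanesulfonyloxy)but-1-en-1-yl]octa-4,6-dienoate | CC/C=C(\OS(=O)(=O)C(F)(F)F)[C@@](CC)(C(=O)OC)[C@@](CC)(C(OCC)OCC)/C=C(C)\C=C\C | intermediate
19 | methyl (2R,3S,4Z,6E)-2-(but-1-yn-1-yl)-3-(diethoxymethyl)-2,3-diethyl-5-methylocta-4,6-dienoate | CCC#C[C@@](CC)(C(=O)OC)[C@@](CC)(C(OCC)OCC)/C=C(C)\C=C\C | intermediate
20 | carbon monoxide | [C-]#[O+] | starting material
21 | methyl (3S,3aR,6S,7R)-6-(diethoxymethyl)-1,6,7-triethyl-3,4-dimethyl-2-oxo-3,3a,6,7-tetrahydro-2H-indene-7-carboxylate | CCOC(OCC)[C@@]1(CC)C=C(C)[C@@H]2C(=C(CC)C(=O)[C@H]2C)[C@@]1(CC)C(=O)OC | intermediate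
22 | methyl (3S,3aR,6S,7R,7aR)-6-(diethoxymethyl)-1,6,7-triethyl-3,4-dimethyl-2-oxo-2,3,3a,6,7,7a-hexahydro-1H-indene-7-carboxylate, both epimers at C1 | CCOC(OCC)[C@@]1(CC)C=C(C)[C@@H]2[C@H](C(CC)C(=O)[C@H]2C)[C@@]1(CC)C(=O)OC | intermediate
23 | methyl (1S,3S,3aR,6S,7R,7aR)-6-(diethoxymethyl)-1,6,7-triethyl-3,4-dimethyl-2-oxo-2,3,3a,6,7,7a-hexahydro-1H-indene-7-carboxylate | CCOC(OCC)[C@@]1(CC)C=C(C)[C@@H]2[C@H]([C@H](CC)C(=O)[C@H]2C)[C@@]1(CC)C(=O)OC | intermediate
24 | methyl (1S,3S,3aR,6S,7R,7aR)-1,6,7-triethyl-6-formyl-3,4-dimethyl-2-oxo-2,3,3a,6,7,7a-hexahydro-1H-indene-7-carboxylate | O=C[C@@]1(CC)C=C(C)[C@@H]2[C@H]([C@H](CC)C(=O)[C@H]2C)[C@@]1(CC)C(=O)OC | intermediate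
25 | propyltriphenylphosphonium bromide | CCC[P+](c1ccccc1)(c1ccccc1)c1ccccc1.[Br-] | starting material
26 | ethyl formate | CCOC=O | starting material
27 | 2-(triphenylphosphoranylidene)butanal | CCC(C=O)=P(c1ccccc1)(c1ccccc1)c1ccccc1 | intermediate
28 | methyl (1S,3S,3aR,6R,7R,7aR)-1,6,7-triethyl-6-[(1E)-2-formylbut-1-en-1-yl]-3,4-dimethyl-2-oxo-2,3,3a,6,7,7a-hexahydro-1H-indene-7-carboxylate | O=C/C(CC)=C/[C@@]1(CC)C=C(C)[C@@H]2[C@H]([C@H](CC)C(=O)[C@H]2C)[C@@]1(CC)C(=O)OC | intermediate
29 | diethyl benzylphosphonate | CCOP(=O)(Cc1ccccc1)OCC | starting material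
30 | methyl (1S,3S,3aR,6R,7R,7aR)-1,6,7-triethyl-6-[(1E,3E)-2-ethyl-4-phenylbuta-1,3-dien-1-yl]-3,4-dimethyl-2-oxo-2,3,3a,6,7,7a-hexahydro-1H-indene-7-carboxylate | CCC(/C=C/c1ccccc1)=C\[C@@]1(CC)C=C(C)[C@@H]2[C@H]([C@H](CC)C(=O)[C@H]2C)[C@@]1(CC)C(=O)OC | intermediate
31 | (1S,3S,3aR,6R,7R,7aR)-1,6,7-triethyl-6-[(1E,3E)-2-ethyl-4-phenylbuta-1,3-dien-1-yl]-3,4-dimethyl-2-oxo-2,3,3a,6,7,7a-hexahydro-1H-indene-7-carboxylic acid | CCC(/C=C/c1ccccc1)=C\[C@@]1(CC)C=C(C)[C@@H]2[C@H]([C@H](CC)C(=O)[C@H]2C)[C@@]1(CC)C(=O)O | target

## Step count and least certain steps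

Total step count: 19 (steps 5 and 16 prepare side components). Longest linear sequence: 17 steps (steps 1–4, 6–15 and 17–19).

**Step 13 (key step).** The most likely failure is insufficient discrimination between the two faces of the C3a=C3 alkene during oxidative cyclisation, because the groups on C6 and C7 that distinguish them are of similar size; a slow insertion of the 1,2-disubstituted diene terminus would show up as unproductive consumption of the alkyne. Fallback, thermodynamic in place of kinetic control: starting from 19 the cycloaddition is run as described and the unwanted diastereomer, methyl (3R,3aS,6S,7R)-6-(diethoxymethyl)-1,6,7-triethyl-3,4-dimethyl-2-oxo-3,3a,6,7-tetrahydro-2H-indene-7-carboxylate F1, is separated and heated with DBU in toluene. C3a–H is γ to the enone and allylic to C4=C5, so it is removed reversibly through the extended dienolate, and C3 equilibrates as an ordinary α'-centre. The epimer with the ester, not the ethyl group, beside the C1 ethyl should be the more stable, so the mixture should drain into 21, where the fallback rejoins the route.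

**Step 7.** The dianion may fragment (loss of the allylic alkoxide to an acylketene) faster than it rearranges across two fully substituted carbons, or the dienolate geometry may not be held, which would erode the C6/C7 relationship. Fallback, a neutral silyl ketene acetal rearrangement with the ketone introduced afterwards: starting from 7, esterification (DCC, DMAP) with 2-[(ethylsulfanyl)carbonyl]butanoic acid F2 (from 5-ethyl-2,2-dimethyl-1,3-dioxane-4,6-dione and ethanethiol) gives the mixed malonate (2R,3E)-4-(diethoxymethyl)hex-3-en-2-yl 2-[(ethylsulfanyl)carbonyl]butanoate F3. Ireland–Claisen rearrangement (LiN(SiMe3)2, Me3SiCl, THF, −78 °C → reflux), whose ketene acetal is chelated in the same sense, gives (2R,3S,4E)-3-(diethoxymethyl)-2,3-diethyl-2-[(ethylsulfanyl)carbonyl]hex-4-enoic acid F4. Methylation (CH3I, K2CO3) gives its methyl ester F5, and n-Pr2CuLi converts the thioester into the butanoyl ketone, which is 12.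

**Step 9.** The bulky α-iodo ylide may add too slowly to an aldehyde that sits on a quaternary carbon next to a second one, so that ylide decomposition or loss of (Z)-selectivity takes over. Fallback, stereodefined stepwise substitution of a gem-dihalide: starting from 13, CCl4/PPh3 gives methyl (2S,3S)-2-butanoyl-5,5-dichloro-3-(diethoxymethyl)-2,3-diethylpent-4-enoate F6. A trans-selective Negishi monomethylation (Me2Zn, PdCl2(DPEphos)) replaces the chlorine trans to C6 and gives methyl (2S,3S,4Z)-2-butanoyl-5-chloro-3-(diethoxymethyl)-2,3-diethylhex-4-enoate F7. Coupling of the remaining chloride with 16 (Pd[P(t-Bu)3]2, Cs2CO3) returns to the route at 17.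

**Step 14.** Electron transfer to the methyl ester may compete with reduction of the enone and destroy the ester; protonation of C7a from the wrong face (cis fusion) is the second concern. Fallback, the carboxyl carried as a carboxylate, which does not accept electrons: starting from 21, LiI in refluxing ethyl acetate demethylates without hydroxide and gives (3S,3aR,6S,7R)-6-(diethoxymethyl)-1,6,7-triethyl-3,4-dimethyl-2-oxo-3,3a,6,7-tetrahydro-2H-indene-7-carboxylic acid F8. The same lithium/ammonia reduction and methoxide equilibration give (1S,3S,3aR,6S,7R,7aR)-6-(diethoxymethyl)-1,6,7-triethyl-3,4-dimethyl-2-oxo-2,3,3a,6,7,7a-hexahydro-1H-indene-7-carboxylic acid F9, and Me3SiCHN2 in methanol re-forms the methyl ester 23.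

**Step 17.** The stabilised formyl ylide is a weak nucleophile and may not add to the neopentyl aldehyde before thermal decomposition sets in. Fallback, the diene built by two stereoretentive couplings on a gem-dibromide: starting from 24, CBr4/PPh3 gives methyl (1S,3S,3aR,6R,7R,7aR)-6-(2,2-dibromoethenyl)-1,6,7-triethyl-3,4-dimethyl-2-oxo-2,3,3a,6,7,7a-hexahydro-1H-indene-7-carboxylate F10. Suzuki–Miyaura coupling with (E)-2-phenylethenylboronic acid (Pd2(dba)3, tri(2-furyl)phosphine, Cs2CO3) reacts at the bromine trans to C6 and gives methyl (1S,3S,3aR,6R,7R,7aR)-6-[(1Z,3E)-2-bromo-4-phenylbuta-1,3-dien-1-yl]-1,6,7-triethyl-3,4-dimethyl-2-oxo-2,3,3a,6,7,7a-hexahydro-1H-indene-7-carboxylate F11. Negishi ethylation of the remaining bromide (Et2Zn, Pd[P(t-Bu)3]2) gives 30.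

## Further compounds

F1 | step 13 | methyl (3R,3aS,6S,7R)-6-(diethoxymethyl)-1,6,7-triethyl-3,4-dimethyl-2-oxo-3,3a,6,7-tetrahydro-2H-indene-7-carboxylate | CCOC(OCC)[C@@]1(CC)C=C(C)[C@H]2C(=C(CC)C(=O)[C@@H]2C)[C@@]1(CC)C(=O)OC
F2 | step 7 | 2-[(ethylsulfanyl)carbonyl]butanoic acid (racemic) | CCSC(=O)C(CC)C(=O)O
F3 | step 7 | (2R,3E)-4-(diethoxymethyl)hex-3-en-2-yl 2-[(ethylsulfanyl)carbonyl]butanoate | CCSC(=O)C(CC)C(=O)O[C@H](C)/C=C(\CC)C(OCC)OCC
F4 | step 7 | (2R,3S,4E)-3-(diethoxymethyl)-2,3-diethyl-2-[(ethylsulfanyl)carbonyl]hex-4-enoic acid | CCSC(=O)[C@@](CC)(C(=O)O)[C@@](CC)(C(OCC)OCC)/C=C/C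
F5 | step 7 | methyl (2R,3S,4E)-3-(diethoxymethyl)-2,3-diethyl-2-[(ethylsulfanyl)carbonyl]hex-4-enoate | CCSC(=O)[C@@](CC)(C(=O)OC)[C@@](CC)(C(OCC)OCC)/C=C/C
F6 | step 9 | methyl (2S,3S)-2-butanoyl-5,5-dichloro-3-(diethoxymethyl)-2,3-diethylpent-4-enoate | CCCC(=O)[C@@](CC)(C(=O)OC)[C@@](CC)(C(OCC)OCC)C=C(Cl)Cl
F7 | step 9 | methyl (2S,3S,4Z)-2-butanoyl-5-chloro-3-(diethoxymethyl)-2,3-diethylhex-4-enoate | CCCC(=O)[C@@](CC)(C(=O)OC)[C@@](CC)(C(OCC)OCC)/C=C(\Cl)C
F8 | step 14 | (3S,3aR,6S,7R)-6-(diethoxymethyl)-1,6,7-triethyl-3,4-dimethyl-2-oxo-3,3a,6,7-tetrahydro-2H-indene-7-carboxylic acid | CCOC(OCC)[C@@]1(CC)C=C(C)[C@@H]2C(=C(CC)C(=O)[C@H]2C)[C@@]1(CC)C(=O)O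
F9 | step 14 | (1S,3S,3aR,6S,7R,7aR)-6-(diethoxymethyl)-1,6,7-triethyl-3,4-dimethyl-2-oxo-2,3,3a,6,7,7a-hexahydro-1H-indene-7-carboxylic acid | CCOC(OCC)[C@@]1(CC)C=C(C)[C@@H]2[C@H]([C@H](CC)C(=O)[C@H]2C)[C@@]1(CC)C(=O)O
F10 | step 17 | methyl (1S,3S,3aR,6R,7R,7aR)-6-(2,2-dibromoethenyl)-1,6,7-triethyl-3,4-dimethyl-2-oxo-2,3,3a,6,7,7a-hexahydro-1H-indene-7-carboxylate | BrC(Br)=C[C@@]1(CC)C=C(C)[C@@H]2[C@H]([C@H](CC)C(=O)[C@H]2C)[C@@]1(CC)C(=O)OC
F11 | step 17 | methyl (1S,3S,3aR,6R,7R,7aR)-6-[(1Z,3E)-2-bromo-4-phenylbuta-1,3-dien-1-yl]-1,6,7-triethyl-3,4-dimethyl-2-oxo-2,3,3a,6,7,7a-hexahydro-1H-indene-7-carboxylate | BrC(/C=C/c1ccccc1)=C\[C@@]1(CC)C=C(C)[C@@H]2[C@H]([C@H](CC)C(=O)[C@H]2C)[C@@]1(CC)C(=O)OC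
A1 | alternative 1 | dimethyl 6-(but-1-yn-1-yl)-1,6,7-triethyl-4-methyl-2-oxo-2,3,3a,6,7,7a-hexahydro-1H-indene-3,7-dicarboxylate, trans-fused, configuration as in the SMILES | CCC#C[C@@]1(CC)C=C(C)[C@@H]2[C@H]([C@H](CC)C(=O)[C@H]2C(=O)OC)[C@@]1(CC)C(=O)OC
A2 | alternative 2 | methyl ester of the target, identical with 30 | CCC(/C=C/c1ccccc1)=C\[C@@]1(CC)C=C(C)[C@@H]2[C@H]([C@H](CC)C(=O)[C@H]2C)[C@@]1(CC)C(=O)OC
A3 | alternative 3 | 6-(but-1-en-2-yl)-2-{[tert-butyl(dimethyl)silyl]oxymethyl}-1,2-diethyl-4-methyl-5-(prop-1-en-2-yl)cyclohex-3-ene-1-carboxylic acid, configuration as in the SMILES | CC(C)(C)[Si](C)(C)OC[C@@]1(CC)C=C(C)[C@@H](C(C)=C)[C@H](C(=C)CC)[C@@]1(CC)C(=O)O
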